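Readings and results were generated by integration for substances that don't exist; noise was put on by code.

Of the 1.00 M of Xa and 1.50 M of Xb in the west flask, one Xa goes into each Xp. Xa is therefore the limiting reagent, and the ceiling at 52 min is 100 percent of it.

| flask | Xa | Xb | Xp | time |
|---|---|---|---|---|
| north-west | 1.00 M | 1.50 M |  |  |
| north-east | 1.00 M | 1.50 M | 0.300 M |  |
| east | 1.50 M | 1.50 M |  |  |
| north | 1.00 M | 0.750 M |  |  |
| west | 1.00 M | 1.50 M |  | 52 min |

| north-west run: time / min | north-west run: [Xp] / M | north-east run: time / min | north-east run: [Xp] / M | east run: time / min | east run: [Xp] / M | north run: time / min | north run: [Xp] / M |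
|---|---|---|---|---|---|---|---|
| 2.2 | 0.153 | 2.2 | 0.454 | 2.2 | 0.201 | 2.2 | 0.096 |
| 4.3 | 0.333 | 4.3 | 0.629 | 4.3 | 0.432 | 4.3 | 0.200 |
| 6.5 | 0.461 | 6.5 | 0.761 | 6.5 | 0.592 | 6.5 | 0.279 |
| 8.7 | 0.557 | 8.7 | 0.847 | 8.7 | 0.702 | 8.7 | 0.340 |
| 11 | 0.618 | 11 | 0.917 | 11 | 0.785 | 11 | 0.385 |
| 13 | 0.655 | 13 | 0.965 | 13 | 0.835 | 13 | 0.414 |

(readings scatter by 0.003 M)

- Overall: Xa + Xb -> Xp.
- Constant volume, constant temperature.
- Bound and free are read together.
- "The second partner" is Xb.
- An order is taken over about fifteen percent of the charge, up and down.

- reaction order in [Xa] at the outset, round the charge of the north-west run, defined at two percent of the Xa turned into Xp (one fixed amount of Xp, the same in the runs compared)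
- reaction order in [Xb] at the outset, round the charge of the north-west run, defined at two percent of the Xa turned into Xp
- Xp in the west run at 52 min, as a share of the Xa charged

The north-west run has the west charge. The north-east run, less its added 0.300 M, follows it closely, ending at 0.665 M against 0.655 M. I treat them as one flask read twice, and their mean last value, 0.660 M, is my floor.

The readings stand about equally apart. Averaged over both runs, the last two steps of Xp are 0.0655 M and 0.0425 M, so each step is 0.649 of the one before. If that ratio holds, the later steps sum to the last step times the ratio over one minus the ratio, which is 0.0785 M. I call this the amount still to come.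

Such a rate falls in proportion to itself, which gives my lower bound, 73.9%. A rate falling with the square of what feeds it leaves twice that amount, which gives my upper bound, 81.7%.

The forecast gives orders of 0.67 in Xa and 0.72 in Xb, and 79% for the west run, with “a possibly slower tail”. That share stands inside my bracket.

The simulation gives orders of 0.49 and 0.38, both lower than the forecast's, and 80.7% for the west run, also inside the bracket.

    Xa + Xb → Xi (0.2706 L mol⁻¹ min⁻¹)
    Xi → Xp (1.032 min⁻¹)
    Xa + Xb ⇌ Xa.Xb, settled at all times (0.9640 L mol⁻¹)
    2 Xa → G (0.1182 L mol⁻¹ min⁻¹)

Above my floor, the west result leaves 0.147 M still to come, 1.87 times my amount, so it lies near the upper bound. In the north run, the same rule on its own last steps gives 0.0526 M, a bracket of 46.7% to 51.9% of the charge, and the Xp of that run comes to half of the charge at 24.3 min. The west shortfall comes from Xa pairing with itself to G: with that step taken away, the west run reaches 99.4% at 52 min.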